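The plan rests on reading the furanone's O–C10(Me)–C1(=O) array (ring A) as a tertiary propargylic alcohol. Its stereocentre, methyl group, oxygen and C1 all come from L-lactic acid. The nine-membered oxacycle (ring B: O, C3–C10) is never closed directly. In the key step, ruthenium adds the C3 carboxyl group of an open-chain alkynyl hydroxy acid to alkyne carbon C1. That acid already carries the α-methylene lactone and the methacrylate. The resulting ten-membered enol lactone passes its acyl group to the adjacent C10 hydroxyl, contracts by one atom to the nine-membered keto lactone, and unveils the methyl ketone. A Claisen closure (C2–C3) then completes the bridged furanone.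

Key step: step 15

Atom numbers, used for all compounds:
- Ring A: C1 (ketone), C2 (=CH), C3 (O-bearing sp2 carbon).
- Bridge: C4 (CH–CH3; the methyl is C15), C5 (CHOH), C6 (CH–O-methacryloyl), C7, C8 (CH–O of lactone ring C), C9 (CH2), C10 (quaternary; its methyl is C14).
- Ring C: C11–C13 (α-methylene lactone).

Assumption: in step 6 the ligand antipode is the one that attacks the Re face of aldehyde 10. Its sense of induction on this β-hydroxy aldehyde is taken to follow that for unbranched aliphatic aldehydes.

Step 1
Reactants: 1 (S)-lactic acid; 2 pivalaldehyde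
Product: 3 (2S,5S)-2-tert-butyl-5-methyl-1,3-dioxolan-4-one (cis)
Conditions: TsOH·H2O (cat.), pentane, reflux, Dean–Stark; crystallisation at low temperature
Reagents that add atoms: pivalaldehyde 2, CC(C)(C)C=O
Why: Acid-catalysed acetalisation with water removal should favour the cis acetal, which crystallises, so the lactate centre is copied into a temporary acetal centre (self-regeneration of stereocentres).

Step 2
Reactants: 3 dioxolanone; 4 allyl bromide
Product: 5 (2S,5R)-2-tert-butyl-5-methyl-5-(prop-2-en-1-yl)-1,3-dioxolan-4-one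
Conditions: LDA, THF, −78 °C; then 4, −78 → −30 °C
Reagents that add atoms: allyl bromide 4, C=CCBr
Why: In this enolate alkylation the planar enolate is attacked anti to the tert-butyl group, so allyl takes the place of H with overall retention and sets C10 as in the target.

Step 3
Reactants: 5 allylated dioxolanone
Product: 6 (2S,5R)-2-tert-butyl-5-methyl-5-(prop-2-en-1-yl)-1,3-dioxolan-4-ol (anomer mixture)
Conditions: DIBAL-H (1.1 equiv), CH2Cl2, −78 °C; aqueous work-up
Reagents that add atoms: none
Why: Low-temperature DIBAL-H reduction should stop at the lactol because the aluminium hemiacetal is stable at −78 °C, and the quaternary C10 is not touched.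

Step 4
Reactants: 6 lactol; 7 dimethyl (1-diazo-2-oxopropyl)phosphonate
Product: 9 (R)-3-methylhex-5-en-1-yn-3-ol, via hydroxy aldehyde 8 (not isolated)
Conditions: 7 (2.5 equiv), K2CO3, MeOH, 0 °C → rt
Reagents that add atoms: dimethyl (1-diazo-2-oxopropyl)phosphonate 7, COP(=O)(OC)C(=[N+]=[N-])C(C)=O
Why: Carbonate in methanol opens the lactol to pivalaldehyde and the non-epimerisable α-hydroxy aldehyde 8, which the Ohira–Bestmann (Seyferth–Gilbert) homologation turns into the terminal alkyne C1≡C2; the excess reagent allows for its consumption by pivalaldehyde.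

Step 5
Reactants: 9 enynol
Product: 10 (R)-3-hydroxy-3-methylpent-4-ynal
Conditions: O3, CH2Cl2, −78 °C; Me2S; used crude
Reagents that add atoms: ozone, [O-][O+]=O
Why: Ozonolysis should cleave the alkene well before the much less reactive terminal alkyne, giving the C8 aldehyde.

Step 6
Reactants: 10 aldehyde; 11 ethyl 2-(bromomethyl)acrylate
Product: 13 (5R)-5-[(2R)-2-hydroxy-2-methylbut-3-yn-1-yl]-3-methylideneoxolan-2-one, via hydroxy ester 12 (not isolated)
Conditions: CrCl2 (10 mol %), Re-selective carbazole-bridged bis(oxazoline) ligand (12 mol %), Mn, Cp2ZrCl2, THF, rt; then PPTS (cat.), toluene, 50 °C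
Reagents that add atoms: ethyl 2-(bromomethyl)acrylate 11, C=C(CBr)C(=O)OCC
Why: This is a catalytic asymmetric Nozaki–Hiyama–Kishi-type 2-(alkoxycarbonyl)allylation followed by lactonisation; C8 is set by the chiral chromium complex (Re-face attack), and the ketone-free, alkyne-bearing side chain is inert to allylchromium.

Step 7
Reactants: 13 α-methylene lactone
Product: 14 (5S)-3-(bromomethyl)-5-[(2R)-2-hydroxy-2-methylbut-3-yn-1-yl]furan-2(5H)-one
Conditions: NBS, AIBN (cat.), PhCF3, 80 °C
Reagents that add atoms: N-bromosuccinimide, O=C1CCC(=O)N1Br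
Why: In this Wohl–Ziegler bromination H is abstracted at allylic C7 and bromine enters at C13 to give the conjugated butenolide; C8 is untouched, and either allylic bromide regioisomer would lead to the same allylzinc in step 8.

Step 8
Reactants: 14 bromomethyl butenolide; 15 acrolein
Product: 16 (4S,5S)-5-[(2R)-2-hydroxy-2-methylbut-3-yn-1-yl]-4-[(1R)-1-hydroxyprop-2-en-1-yl]-3-methylideneoxolan-2-one
Conditions: Zn dust, THF/sat. aq. NH4Cl, 0 °C → rt
Reagents that add atoms: acrolein 15, C=CC=O
Why: In this Barbier allylation with allylic transposition, C7 bonds anti to the C9 side chain (giving the trans lactone), and the ring-locked E-type allylzinc reacts through a Zimmerman–Traxler chair with the vinyl group equatorial, which sets C6 anti to C8 and regenerates the α-methylene group.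

Step 9
Reactants: 16 diol lactone; 17 methacrylic anhydride
Product: 18 6-O-methacrylate of 16 (6R,7R,8S,10R)
Conditions: 17 (1.1 equiv), DMAP (cat.), Et3N, CH2Cl2, 0 °C
Reagents that add atoms: methacrylic anhydride 17, C=C(C)C(=O)OC(=O)C(C)=C
Why: DMAP-catalysed acylation should take the secondary C6 hydroxyl and leave the hindered tertiary propargylic C10 hydroxyl free, with no stereocentre affected.

Step 10
Reactants: 18 methacrylate
Product: 19 C5 aldehyde (6S,7R,8S,10R)
Conditions: O3, CH2Cl2, −78 °C (Sudan red end point); Me2S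
Reagents that add atoms: ozone, [O-][O+]=O
Why: Ozonolysis should select the vinyl group because it is the only alkene not conjugated to a carbonyl group, while the two acrylate units and the alkyne react far more slowly.

Step 11
Reactants: 20 (S)-4-benzyl-1,3-thiazolidine-2-thione; 21 propionyl chloride
Product: 22 (S)-4-benzyl-3-propionyl-1,3-thiazolidine-2-thione
Conditions: Et3N, DMAP (cat.), CH2Cl2, 0 °C
Reagents that add atoms: propionyl chloride 21, CCC(=O)Cl
Why: This is a simple N-acylation of the auxiliary that brings in C3, C4 and C15.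

Step 12
Reactants: 19 aldehyde; 22 N-propionyl auxiliary
Product: 23 syn-aldol adduct (4S,5S,6S,7R,8S,10R)
Conditions: 22 (1.5 equiv), TiCl4, i-Pr2NEt, NMP, CH2Cl2, 0 → −78 °C; then 19
Reagents that add atoms: N-propionyl thiazolidinethione 22, CCC(=O)N1[C@@H](Cc2ccccc2)CSC1=S
Why: In this auxiliary-controlled titanium-enolate aldol (Evans-syn sense) the Z-enolate and chair transition state give the C4/C5 syn pair and the benzyl group fixes the enolate face, which should override the weak facial bias that α-oxygenated aldehydes show toward Z-enolates.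

Step 13
Reactants: 23 aldol adduct
Product: 24 5-O-triethylsilyl ether of 23
Conditions: TESOTf (1.1 equiv), 2,6-lutidine, CH2Cl2, −78 °C
Reagents that add atoms: triethylsilyl triflate, CC[Si](CC)(CC)OS(=O)(=O)C(F)(F)F
Why: Low-temperature silylation should take the secondary C5 hydroxyl before the tertiary C10 hydroxyl, blocking retro-aldol and acyl migration from O-6 in the later basic step.

Step 14
Reactants: 24 silyl ether
Product: 25 seco acid (4S,5S,6S,7R,8S,10R)
Conditions: LiOH (1.2 equiv), THF/H2O, 0 °C, short; then aq. HCl to pH 3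
Reagents that add atoms: lithium hydroxide, [Li+].[OH-]
Why: The N-acyl thiazolidinethione behaves as an active amide, so hydrolysis should outrun attack on the hindered conjugated methacrylate, and any reversible opening of ring C recloses on acidification.

Step 15
Reactants: 25 seco acid
Product: 27 nine-membered keto lactone (C3(=O)–O–C10, acetyl on C10), via ten-membered enol lactone 26 (not isolated)
Conditions: [Ru(μ-O2CH)(CO)2(PPh3)]2 (5 mol %), BHT, toluene, 90 °C, slow addition of 25 (final about 1 mM)
Reagents that add atoms: none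
Why: Proposed new method: the closest known reaction is the intermolecular ruthenium-catalysed addition of carboxylic acids to tertiary propargylic alcohols, which gives β-oxopropyl esters by Markovnikov addition and acyl migration, and here it is run within one molecule. The ruthenium carboxylate of 25 binds the alkyne and delivers oxygen to the inner carbon C1 (10-exo-dig), giving enol lactone 26. The C10 hydroxyl, 1,2 to the enol oxygen, attacks C3 (5-exo-trig, dioxolane-type tetrahedral intermediate) and expels the enol, so the enol oxygen and C1 leave the ring, the C10 oxygen enters it, and the ten-membered ring contracts to nine-membered lactone 27, driven by the enol ester to ketone conversion. No stereocentre is formed or touched, because the C10–O bond stays intact and the lactic acid configuration is kept. The step needs Markovnikov regiochemistry, which the propargylic hydroxyl secures, and cyclisation over oligomerisation, which slow addition and the binding of both termini to one metal centre should favour. O-5 is silylated and O-6 acylated, so no smaller lactone can form.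

Step 16
Reactants: 27 keto lactone
Product: 30 target CNP0195404.1, via hemiketal 28 (not isolated), via silylated furanone 29 (not isolated)
Conditions: LiHMDS (2.2 equiv), THF, −78 → −40 °C; then HF·pyridine, −40 °C → rt
Reagents that add atoms: none
Why: This is the classical intramolecular Claisen condensation of an α-acyloxy ketone to a 3(2H)-furanone: the methyl ketone is the kinetically most acidic site, its enolate closes C2–C3 on the lactone carbonyl (5-exo-trig), and HF·pyridine dehydrates hemiketal 28 and removes the silyl group, with ring B kept and no stereocentre changed.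

Compound list
1 | (S)-lactic acid | C[C@H](O)C(=O)O | starting material
2 | pivalaldehyde | CC(C)(C)C=O | starting material
3 | (2S,5S)-2-tert-butyl-5-methyl-1,3-dioxolan-4-one | C[C@@H]1O[C@H](C(C)(C)C)OC1=O | intermediate
4 | allyl bromide | C=CCBr | starting material
5 | (2S,5R)-2-tert-butyl-5-methyl-5-(prop-2-en-1-yl)-1,3-dioxolan-4-one | C=CC[C@@]1(C)O[C@H](C(C)(C)C)OC1=O | intermediate
6 | (2S,5R)-2-tert-butyl-5-methyl-5-(prop-2-en-1-yl)-1,3-dioxolan-4-ol | C=CC[C@@]1(C)O[C@H](C(C)(C)C)OC1O | intermediate
7 | dimethyl (1-diazo-2-oxopropyl)phosphonate | COP(=O)(OC)C(=[N+]=[N-])C(C)=O | starting material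
8 | (R)-2-hydroxy-2-methylpent-4-enal | C=CC[C@@](C)(O)C=O | intermediate
9 | (R)-3-methylhex-5-en-1-yn-3-ol | C=CC[C@@](C)(O)C#C | intermediate
10 | (R)-3-hydroxy-3-methylpent-4-ynal | O=CC[C@@](C)(O)C#C | intermediate
11 | ethyl 2-(bromomethyl)acrylate | C=C(CBr)C(=O)OCC | starting material
12 | ethyl (4R,6R)-4,6-dihydroxy-6-methyl-2-methylideneoct-7-ynoate | CCOC(=O)C(=C)C[C@@H](O)C[C@@](C)(O)C#C | intermediate
13 | (5R)-5-[(2R)-2-hydroxy-2-methylbut-3-yn-1-yl]-3-methylideneoxolan-2-one | C=C1C[C@H](C[C@@](C)(O)C#C)OC1=O | intermediate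
14 | (5S)-3-(bromomethyl)-5-[(2R)-2-hydroxy-2-methylbut-3-yn-1-yl]furan-2(5H)-one | BrCC1=C[C@H](C[C@@](C)(O)C#C)OC1=O | intermediate
15 | acrolein | C=CC=O | starting material
16 | (4S,5S)-5-[(2R)-2-hydroxy-2-methylbut-3-yn-1-yl]-4-[(1R)-1-hydroxyprop-2-en-1-yl]-3-methylideneoxolan-2-one | C=C[C@@H](O)[C@@H]1C(=C)C(=O)O[C@H]1C[C@@](C)(O)C#C | intermediate
17 | methacrylic anhydride | C=C(C)C(=O)OC(=O)C(C)=C | starting material
18 | 6-O-methacrylate of 16 | C=C[C@@H](OC(=O)C(C)=C)[C@@H]1C(=C)C(=O)O[C@H]1C[C@@](C)(O)C#C | intermediate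
19 | C5 aldehyde | O=C[C@@H](OC(=O)C(C)=C)[C@@H]1C(=C)C(=O)O[C@H]1C[C@@](C)(O)C#C | intermediate
20 | (S)-4-benzyl-1,3-thiazolidine-2-thione | S=C1N[C@@H](Cc2ccccc2)CS1 | starting material
21 | propionyl chloride | CCC(=O)Cl | starting material
22 | (S)-4-benzyl-3-propionyl-1,3-thiazolidine-2-thione | CCC(=O)N1[C@@H](Cc2ccccc2)CSC1=S | intermediate
23 | syn-aldol adduct | S=C1SC[C@H](Cc2ccccc2)N1C(=O)[C@@H](C)[C@H](O)[C@@H](OC(=O)C(C)=C)[C@@H]3C(=C)C(=O)O[C@H]3C[C@@](C)(O)C#C | intermediate
24 | 5-O-triethylsilyl ether of 23 | S=C1SC[C@H](Cc2ccccc2)N1C(=O)[C@@H](C)[C@H](O[Si](CC)(CC)CC)[C@@H](OC(=O)C(C)=C)[C@@H]3C(=C)C(=O)O[C@H]3C[C@@](C)(O)C#C | intermediate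
25 | seco acid | OC(=O)[C@@H](C)[C@H](O[Si](CC)(CC)CC)[C@@H](OC(=O)C(C)=C)[C@@H]1C(=C)C(=O)O[C@H]1C[C@@](C)(O)C#C | intermediate
26 | ten-membered enol lactone | C=C1OC(=O)[C@@H](C)[C@H](O[Si](CC)(CC)CC)[C@@H](OC(=O)C(C)=C)[C@@H]2C(=C)C(=O)O[C@H]2C[C@@]1(C)O | intermediate
27 | nine-membered keto lactone | CC(=O)[C@@]1(C)C[C@@H]2OC(=O)C(=C)[C@H]2[C@H](OC(=O)C(C)=C)[C@@H](O[Si](CC)(CC)CC)[C@H](C)C(=O)O1 | intermediate
28 | hemiketal (3-hydroxy-2,3-dihydrofuranone) | C=C(C)C(=O)O[C@@H]1[C@@H](O[Si](CC)(CC)CC)[C@H](C)C2(O)CC(=O)[C@@](C)(C[C@@H]3OC(=O)C(=C)[C@@H]13)O2 | intermediate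
29 | 5-O-triethylsilyl ether of the target | C=C(C)C(=O)O[C@@H]1[C@@H](O[Si](CC)(CC)CC)[C@H](C)C2=CC(=O)[C@@](C)(C[C@@H]3OC(=O)C(=C)[C@@H]13)O2 | intermediate
30 | CNP0195404.1 (4S,5S,6S,7R,8S,10R) | C=C(C)C(=O)O[C@@H]1[C@@H](O)[C@H](C)C2=CC(=O)[C@@](C)(C[C@@H]3OC(=O)C(=C)[C@@H]13)O2 | target

Total steps: 16. Longest linear sequence: 15 (steps 1–10 and 12–16).

Steps most likely to fail

**1. Step 15.** Intermolecular acid–alkyne addition (oligomerisation) may outrun the entropically costly ten-membered closure, or the catalyst may become too slow at high dilution.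

The fallback sets out from 19 and comes back at 27, uses known reaction types, and keeps the same ring contraction. The tertiary alcohol of 19 is capped with N-(trimethylsilyl)imidazole to give trimethylsilyl ether F1. Intermolecular Markovnikov addition of 2-bromopropanoic acid to its alkyne ((Ph3P)AuCl/AgPF6, toluene, 60 °C) gives open enol ester F2. SmI2 in THF at −78 °C closes C4–C5 by an intramolecular Reformatsky reaction, a known route to medium-ring lactones, giving ten-membered hydroxy enol lactone F3. TESOTf/2,6-lutidine then gives bis-silyl ether F4. Citric acid in methanol removes only the trimethylsilyl group, and the freed C10 hydroxyl triggers the acyl shift to 27. The price is that C4 and C5 then depend on the cyclic transition state rather than on the auxiliary.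

**2. Step 16.** The amide base or the enolates may add to the two acrylate units, or C4 may be enolised, before the hindered lactone carbonyl is attacked.

The fallback sets out from 27 and comes back at 29. TMSOTf/Et3N converts the only enolisable ketone into silyl enol ether F5, and NBS gives bromo ketone F6. PPh3 gives phosphonium bromide F7, and Et3N gives stabilised ylide F8. On heating in toluene, F8 closes C2=C3 by an intramolecular Wittig reaction on the lactone carbonyl to give 29. HF·pyridine then gives 30 as in step 16.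

**3. Step 14.** Hydroxide may cleave the methacrylate or add to the α-methylene lactone faster than it cleaves the hindered acyl auxiliary.

The fallback sets out from 24 and comes back at 25. Allyl alcohol with DMAP displaces the auxiliary to give allyl ester F9, and Pd(PPh3)4 with morpholine removes the allyl group under neutral conditions to give 25.

Further compounds
F1 | step 15 | 10-O-trimethylsilyl ether of 19 | O=C[C@@H](OC(=O)C(C)=C)[C@@H]1C(=C)C(=O)O[C@H]1C[C@@](C)(O[Si](C)(C)C)C#C
F2 | step 15 | open enol 2-bromopropanoate | C=C(OC(=O)C(C)Br)[C@](C)(O[Si](C)(C)C)C[C@@H]1OC(=O)C(=C)[C@H]1[C@H](OC(=O)C(C)=C)C=O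
F3 | step 15 | ten-membered hydroxy enol lactone, 10-O-trimethylsilyl | C=C1OC(=O)[C@@H](C)[C@H](O)[C@@H](OC(=O)C(C)=C)[C@@H]2C(=C)C(=O)O[C@H]2C[C@@]1(C)O[Si](C)(C)C
F4 | step 15 | bis-silyl ether of the ten-membered enol lactone | C=C1OC(=O)[C@@H](C)[C@H](O[Si](CC)(CC)CC)[C@@H](OC(=O)C(C)=C)[C@@H]2C(=C)C(=O)O[C@H]2C[C@@]1(C)O[Si](C)(C)C
F5 | step 16 | trimethylsilyl enol ether of 27 | C=C(O[Si](C)(C)C)[C@@]1(C)C[C@@H]2OC(=O)C(=C)[C@H]2[C@H](OC(=O)C(C)=C)[C@@H](O[Si](CC)(CC)CC)[C@H](C)C(=O)O1
F6 | step 16 | bromomethyl ketone | BrCC(=O)[C@@]1(C)C[C@@H]2OC(=O)C(=C)[C@H]2[C@H](OC(=O)C(C)=C)[C@@H](O[Si](CC)(CC)CC)[C@H](C)C(=O)O1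
F7 | step 16 | phosphonium bromide | [Br-].O=C(C[P+](c3ccccc3)(c3ccccc3)c3ccccc3)[C@@]1(C)C[C@@H]2OC(=O)C(=C)[C@H]2[C@H](OC(=O)C(C)=C)[C@@H](O[Si](CC)(CC)CC)[C@H](C)C(=O)O1
F8 | step 16 | keto phosphorane | O=C(C=P(c3ccccc3)(c3ccccc3)c3ccccc3)[C@@]1(C)C[C@@H]2OC(=O)C(=C)[C@H]2[C@H](OC(=O)C(C)=C)[C@@H](O[Si](CC)(CC)CC)[C@H](C)C(=O)O1
F9 | step 14 | allyl ester of 25 | C=CCOC(=O)[C@@H](C)[C@H](O[Si](CC)(CC)CC)[C@@H](OC(=O)C(C)=C)[C@@H]1C(=C)C(=O)O[C@H]1C[C@@](C)(O)C#C
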